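**Strategy.** Ring A is cut across C1-C2 and C5-C6. Its two carbon substituents sit on adjacent C1/C6 and its two hydroxyls on adjacent C3/C4, so C1/C6 map onto an alkyne and C2-C5 onto a symmetrical 2,3-dioxygenated butadiene. One thermal Diels-Alder reaction therefore builds the whole ring with all four substituents in place and no regiochemical question. The dienophile is a methyl 4-arylbut-2-ynoate that already holds ring B with its bromine. The ring B catechol is masked as a bis-pivalate, which silences ring B during the late ring A bromination and falls off in the final hydride reduction. Oxidation of the enediol ether, C5 bromination and i-Bu2AlH reduction complete the synthesis.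

Key step: step 7

**Remarks before the steps**
- Numbering: ring A is C1 (CH2OH), C2 (H), C3 (OH), C4 (OH), C5 (Br), C6 (CH2 bridge). Ring B is C1' (bridge), C2' (H), C3' (OH), C4' (OH), C5' (Br), C6' (H). The target has no stereocentre.
- Ring B protection: ring B travels as acyloxy groups, not alkoxy groups. An alkoxy group at C3' would activate C6' (para to it) toward bromine and compete with ring A C5. Two pivaloyloxy groups plus the bromine switch ring B off.
- End game: no Lewis-acid ether cleavage is run at the end. The C1 CH2OH lies para to the C4 OH and ionises easily, so boron halides would cause benzylic substitution and Friedel-Crafts oligomerisation. The pivalates instead leave under the same hydride that makes the CH2OH group.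
- Oxidation level: the cycloadduct is an enediol ether, at the acyloin level. One two-electron oxidation gives the 1,2-dione, which is a tautomer of the catechol.
- Assumption: adduct 10 is carried on without chromatography, because trimethylsilyl enol ethers hydrolyse on silica.

**Route**

Step 1
Reactants: 1 5-bromovanillin (3-bromo-4-hydroxy-5-methoxybenzaldehyde)
Product: 2 3-bromo-4,5-dihydroxybenzaldehyde
Conditions: AlCl3, pyridine, CH2Cl2, reflux; then aq. HCl
Reagents that add atoms: none
Why: Chelation-directed demethylation of a guaiacol, in which aluminium binds the phenoxide and the neighbouring methoxy oxygen so that pyridine takes the methyl group in an SN2 step, leaving the aldehyde and the aryl bromide alone.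

Step 2
Reactants: 2 3-bromo-4,5-dihydroxybenzaldehyde
Product: 3 3-bromo-4,5-bis(pivaloyloxy)benzaldehyde
Conditions: PivCl, Et3N, DMAP (cat.), CH2Cl2, 0 °C to rt
Reagents that add atoms: pivaloyl chloride, CC(C)(C)C(Cl)=O
Why: Nucleophile-catalysed O-acylation of both phenols gives hindered aryl esters that should withstand the weak base and the heat to come and that lower the electron density of ring B.

Step 3
Reactants: 3 3-bromo-4,5-bis(pivaloyloxy)benzaldehyde
Product: 4 [3-bromo-4,5-bis(pivaloyloxy)phenyl]methanol
Conditions: NaBH4, THF/EtOH, -10 °C; aq. NH4Cl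
Reagents that add atoms: none
Why: Chemoselective borohydride reduction of an aromatic aldehyde, which at low temperature is much faster than attack on the hindered pivalates.

Step 4
Reactants: 4 [3-bromo-4,5-bis(pivaloyloxy)phenyl]methanol
Product: 5 3-bromo-4,5-bis(pivaloyloxy)benzyl bromide
Conditions: PBr3, CH2Cl2, 0 °C
Reagents that add atoms: phosphorus tribromide, BrP(Br)Br
Why: Conversion of a primary benzylic alcohol into the bromide through its phosphite ester and SN2 displacement by bromide, under conditions that leave aryl esters intact.

Step 5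
Reactants: 5 3-bromo-4,5-bis(pivaloyloxy)benzyl bromide; 6 methyl propiolate
Product: 7 methyl 4-[3-bromo-4,5-bis(pivaloyloxy)phenyl]but-2-ynoate
Conditions: CuI (20 mol %), K2CO3, MeCN, rt to 40 °C, Ar
Reagents that add atoms: none
Why: Copper-catalysed alkynylation of a benzylic halide (sp-sp3 coupling of a terminal alkyne), in which the acidic propiolate C-H is activated by CuI and the sparingly soluble carbonate and the benzylic C-Br bond is displaced, while the aryl C-Br bond does not react with monovalent copper at this temperature and the weak heterogeneous base limits propargyl-allenyl isomerisation.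

Step 6
Reactants: 8 butane-2,3-dione
Product: 9 2,3-bis(trimethylsilyloxy)buta-1,3-diene
Conditions: TMSOTf, Et3N, Et2O, 0 °C to rt; distillation
Reagents that add atoms: trimethylsilyl trifluoromethanesulfonate, C[Si](C)(C)OS(=O)(=O)C(F)(F)F
Why: Twofold soft enolisation and O-silylation (silyl enol ether formation) of the 1,2-diketone, each methyl group losing one proton, gives the symmetrical 2,3-dioxygenated diene.

Step 7
Reactants: 7 methyl 4-[3-bromo-4,5-bis(pivaloyloxy)phenyl]but-2-ynoate; 9 2,3-bis(trimethylsilyloxy)buta-1,3-diene
Product: 10 methyl 2-[3-bromo-4,5-bis(pivaloyloxy)benzyl]-4,5-bis(trimethylsilyloxy)cyclohexa-1,4-diene-1-carboxylate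
Conditions: 9 (3 equiv), BHT (cat.), toluene, sealed tube, 150 °C, Ar; volatiles removed in vacuo
Reagents that add atoms: none
Why: A concerted, thermally allowed, normal-electron-demand [4+2] cycloaddition joins the s-cis form of diene 9, whose HOMO is raised by two silyloxy groups, to the alkyne of 7, whose LUMO is lowered by the ester; the closest known reaction type is the Diels-Alder reaction of 2,3-bis(silyloxy)buta-1,3-dienes with acetylenic esters. Ring A closes as a six-membered carbocycle in an intermolecular two-bond annulation, C1-C2 and C5-C6 forming together, with C2-C5 coming from the diene and C1/C6 from the alkyne. No stereocentre arises, because every ring atom of 10 is either sp2 or a CH2 group. No regiocontrol is needed, since 9 is symmetrical and both orientations give the same adduct. The selectivity that is needed is chemoselectivity: the aryl bromide, the pivalates and the methyl ester are thermally inert, and neutral, base-free, anhydrous conditions with excess diene hold back prototropic drift of the doubly activated CH2 group and hydrolysis of the enol ethers. The benzyl group on the beta carbon slows the reaction, which is why forcing temperature is planned and why the route carries its risk here.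

Step 8
Reactants: 10 methyl 2-[3-bromo-4,5-bis(pivaloyloxy)benzyl]-4,5-bis(trimethylsilyloxy)cyclohexa-1,4-diene-1-carboxylate
Product: 12 methyl 2-[3-bromo-4,5-bis(pivaloyloxy)benzyl]-4,5-dihydroxybenzoate, via ring A 1,2-dione 11 (not isolated)
Conditions: NBS (1.0 equiv), THF, -78 °C to rt; then 1 M HCl
Reagents that add atoms: none
Why: Electrophilic bromine attacks the very electron-rich enediol bis(silyl ether) far faster than any arene, the alpha-bromo alpha-silyloxy ketone collapses with loss of the silyl bromide to the 1,2-dione (the known oxidation of 1,2-bis(silyloxy)alkenes), and twofold keto-enol tautomerisation driven by aromatisation delivers the catechol.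

Step 9
Reactants: 12 methyl 2-[3-bromo-4,5-bis(pivaloyloxy)benzyl]-4,5-dihydroxybenzoate
Product: 13 methyl 3-bromo-2-[3-bromo-4,5-bis(pivaloyloxy)benzyl]-4,5-dihydroxybenzoate
Conditions: Br2 (1.0 equiv), AcOH/CH2Cl2, 0 °C to rt
Reagents that add atoms: bromine, BrBr
Why: Electrophilic aromatic bromination should go to ring A C5, which is ortho to the C4 OH and the C6 alkyl group and meta to the ester (the position taken in protocatechuate esters), whereas attack at C2 would place positive charge on the ester-bearing C1, and ring B with two acyloxy groups and a bromine is far less nucleophilic than the free catechol.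

Step 10
Reactants: 13 methyl 3-bromo-2-[3-bromo-4,5-bis(pivaloyloxy)benzyl]-4,5-dihydroxybenzoate
Product: 14 5-hydroxyisoavrainvilleol, 3-bromo-4-[(3-bromo-4,5-dihydroxyphenyl)methyl]-5-(hydroxymethyl)benzene-1,2-diol
Conditions: i-Bu2AlH (10 equiv), THF, -78 °C to 0 °C; aq. potassium sodium tartrate, then citric acid to pH 4-5, EtOAc, Ar
Reagents that add atoms: none
Why: Global hydride reduction of esters, in which excess i-Bu2AlH deprotonates the two phenols, reduces the benzoate to the C1 CH2OH group and cleaves both aryl pivalates reductively, while aryl bromides are inert to this reagent and the low temperature discourages loss of the benzylic oxygen para to C4-O.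

**Compound list**
1 | 5-bromovanillin | COc1cc(C=O)cc(Br)c1O | starting material
2 | 3-bromo-4,5-dihydroxybenzaldehyde | O=Cc1cc(O)c(O)c(Br)c1 | intermediate
3 | 3-bromo-4,5-bis(pivaloyloxy)benzaldehyde | O=Cc1cc(OC(=O)C(C)(C)C)c(OC(=O)C(C)(C)C)c(Br)c1 | intermediate
4 | [3-bromo-4,5-bis(pivaloyloxy)phenyl]methanol | OCc1cc(OC(=O)C(C)(C)C)c(OC(=O)C(C)(C)C)c(Br)c1 | intermediate
5 | 3-bromo-4,5-bis(pivaloyloxy)benzyl bromide | BrCc1cc(OC(=O)C(C)(C)C)c(OC(=O)C(C)(C)C)c(Br)c1 | intermediate
6 | methyl propiolate | C#CC(=O)OC | starting material
7 | methyl 4-[3-bromo-4,5-bis(pivaloyloxy)phenyl]but-2-ynoate | COC(=O)C#CCc1cc(OC(=O)C(C)(C)C)c(OC(=O)C(C)(C)C)c(Br)c1 | intermediate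
8 | butane-2,3-dione | CC(=O)C(C)=O | starting material
9 | 2,3-bis(trimethylsilyloxy)buta-1,3-diene | C=C(O[Si](C)(C)C)C(=C)O[Si](C)(C)C | intermediate
10 | methyl 2-[3-bromo-4,5-bis(pivaloyloxy)benzyl]-4,5-bis(trimethylsilyloxy)cyclohexa-1,4-diene-1-carboxylate | COC(=O)C1=C(Cc2cc(OC(=O)C(C)(C)C)c(OC(=O)C(C)(C)C)c(Br)c2)CC(O[Si](C)(C)C)=C(O[Si](C)(C)C)C1 | intermediate
11 | methyl 2-[3-bromo-4,5-bis(pivaloyloxy)benzyl]-4,5-dioxocyclohex-1-ene-1-carboxylate (not isolated) | COC(=O)C1=C(Cc2cc(OC(=O)C(C)(C)C)c(OC(=O)C(C)(C)C)c(Br)c2)CC(=O)C(=O)C1 | intermediate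
12 | methyl 2-[3-bromo-4,5-bis(pivaloyloxy)benzyl]-4,5-dihydroxybenzoate | COC(=O)c1cc(O)c(O)cc1Cc1cc(OC(=O)C(C)(C)C)c(OC(=O)C(C)(C)C)c(Br)c1 | intermediate
13 | methyl 3-bromo-2-[3-bromo-4,5-bis(pivaloyloxy)benzyl]-4,5-dihydroxybenzoate | COC(=O)c1cc(O)c(O)c(Br)c1Cc1cc(OC(=O)C(C)(C)C)c(OC(=O)C(C)(C)C)c(Br)c1 | intermediate
14 | 5-hydroxyisoavrainvilleol | OCc1cc(O)c(O)c(Br)c1Cc1cc(O)c(O)c(Br)c1 | target

**Step count**
Total step count: 10.
Longest linear sequence: 9 steps (1, 2, 3, 4, 5, 7, 8, 9, 10). Step 6 is a one-step side branch.

**The three steps most likely to fail**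

1. Step 7 (Diels-Alder reaction).
   - Risk: the cycloaddition to a beta-substituted, singly activated alkyne may be slower than thermal degradation of the diene and prototropic drift of the dienophile.
   - Fallback: it sets out from 7 and comes back at 12. Compound 7 is isomerised on purpose with catalytic Et3N in CH2Cl2 to the aryl- and ester-conjugated allene methyl 4-[3-bromo-4,5-bis(pivaloyloxy)phenyl]buta-2,3-dienoate F1. Allenic esters are established dienophiles that react at the ester-bearing C=C bond below the temperature an internal ynoate needs. Heating F1 with 9 in toluene at about 100 °C should form the same C1-C2 and C5-C6 bonds and give methyl 2-[3-bromo-4,5-bis(pivaloyloxy)benzylidene]-4,5-bis(trimethylsilyloxy)cyclohex-4-ene-1-carboxylate F2. NBS, used as in step 8, then gives methyl 2-[3-bromo-4,5-bis(pivaloyloxy)benzylidene]-4,5-dioxocyclohexane-1-carboxylate F3. Double enolisation and a shift of the acidic C1 proton to the exocyclic carbon, catalysed by the acid formed or by a trace of Et3N, aromatise F3 to 12. The stereocentre and the alkene geometry of F2 and F3 are erased in that step.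

2. Step 5 (benzyl-alkynyl coupling).
   - Risk: base-induced propargyl-to-allenyl isomerisation of the product, oxidative homocoupling or oligomerisation of the propiolate, and carbonate-induced loss of a pivalate.
   - Fallback: it sets out from 5 and 6 and comes back at 7, replacing the basic copper chemistry by a neutral Stille coupling. Compound 6 is stannylated with Bu3SnOMe, neat, with the methanol removed under vacuum, to give methyl 3-(tributylstannyl)prop-2-ynoate F4. F4 is then coupled with 5 under Pd(PPh3)4 in THF at 50 °C. Zerovalent palladium should insert into the benzylic C-Br bond ahead of the aryl C-Br bond, and no base is present to move the triple bond.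

3. Step 10 (global reduction).
   - Risk: over-reduction through loss of the benzylic oxygen assisted by the para aluminium phenoxide, stalling of the reduction at the electron-rich benzoate, and loss of the air-sensitive polyphenol in the aluminium work-up.
   - Fallback: it sets out from 13 and comes back at 14, staging the deprotection. The ring A catechol is silylated (TBSCl, imidazole, DMF) to methyl 3-bromo-2-[3-bromo-4,5-bis(pivaloyloxy)benzyl]-4,5-bis(tert-butyldimethylsilyloxy)benzoate F5, so that no phenoxide stands para to C1 during the hydride step. i-Bu2AlH in CH2Cl2 at -78 °C then gives 3-bromo-5-{[2-bromo-3,4-bis(tert-butyldimethylsilyloxy)-6-(hydroxymethyl)phenyl]methyl}benzene-1,2-diol F6. Et3N·3HF in THF at 0 °C removes the silyl groups under nearly neutral conditions to give 14.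

**Further compounds**
F1 | step 7 | methyl 4-[3-bromo-4,5-bis(pivaloyloxy)phenyl]buta-2,3-dienoate (racemic allene) | COC(=O)C=C=Cc1cc(OC(=O)C(C)(C)C)c(OC(=O)C(C)(C)C)c(Br)c1
F2 | step 7 | methyl 2-[3-bromo-4,5-bis(pivaloyloxy)benzylidene]-4,5-bis(trimethylsilyloxy)cyclohex-4-ene-1-carboxylate (racemic, alkene geometry not controlled) | COC(=O)C1CC(O[Si](C)(C)C)=C(O[Si](C)(C)C)CC1=Cc1cc(OC(=O)C(C)(C)C)c(OC(=O)C(C)(C)C)c(Br)c1
F3 | step 7 | methyl 2-[3-bromo-4,5-bis(pivaloyloxy)benzylidene]-4,5-dioxocyclohexane-1-carboxylate (racemic, alkene geometry not controlled) | COC(=O)C1CC(=O)C(=O)CC1=Cc1cc(OC(=O)C(C)(C)C)c(OC(=O)C(C)(C)C)c(Br)c1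
F4 | step 5 | methyl 3-(tributylstannyl)prop-2-ynoate | CCCC[Sn](CCCC)(CCCC)C#CC(=O)OC
F5 | step 10 | methyl 3-bromo-2-[3-bromo-4,5-bis(pivaloyloxy)benzyl]-4,5-bis(tert-butyldimethylsilyloxy)benzoate | COC(=O)c1cc(O[Si](C)(C)C(C)(C)C)c(O[Si](C)(C)C(C)(C)C)c(Br)c1Cc1cc(OC(=O)C(C)(C)C)c(OC(=O)C(C)(C)C)c(Br)c1
F6 | step 10 | 3-bromo-5-{[2-bromo-3,4-bis(tert-butyldimethylsilyloxy)-6-(hydroxymethyl)phenyl]methyl}benzene-1,2-diol | OCc1cc(O[Si](C)(C)C(C)(C)C)c(O[Si](C)(C)C(C)(C)C)c(Br)c1Cc1cc(O)c(O)c(Br)c1
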